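**Retrosynthetic overview**
1. Target ⇐ silyl ether cleavage ⇐ B-alkyl Suzuki–Miyaura coupling (C13–C14) of a C11-vinyl bicyclic lactone with (Z)-3-iodo-2-methylallyl acetate.
2. Bicyclic lactone ⇐ one-flask biomimetic double epoxide opening of an acyclic (6S,7S,10S,11S)-bis-epoxy C18 acid. The ε-lactone forms first (carboxyl opens the 6,7-epoxide at C7), then the oxepane/1,4-dioxanone (C6–OH opens the 10,11-epoxide at C11). The C11 vinyl group steers the second opening and later becomes C12–C13.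
3. Bis-epoxide ⇐ Shi epoxidation (C6=C7) and Sharpless epoxidation (C10=C11) of a dienol; C18 is oxidised last so that acid formation triggers the cascade.
4. Dienol ⇐ B-alkyl Suzuki coupling (C9–C10) of a nerol-derived 1,3-diene with (Z)-2-(iodomethylidene)but-3-en-1-ol; both Z-alkenyl iodides come from copper-catalysed anti-carbomagnesiation of propargyl alcohol.

Assumption and conventions: locants C1–C18 follow the acyclic diterpene chain (C1 = CH2OH carbon, C16 = CH2OAc carbon, C18 = lactone carbonyl; target = 2Z,14Z,6S,7R,10S,11R as drawn); TBS = tert-butyldimethylsilyl, 9-BBN = 9-borabicyclo[3.3.1]nonane.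

**Route**

Step 1
Reactants: 1 nerol [(2Z)-3,7-dimethylocta-2,6-dien-1-ol]
Product: 2 tert-butyl{[(2Z)-3,7-dimethylocta-2,6-dien-1-yl]oxy}dimethylsilane (neryl TBS ether)
Conditions: TBSCl, imidazole, DMF, 0 °C → rt
Reagents that add atoms: tert-butyldimethylsilyl chloride, CC(C)(C)[Si](C)(C)Cl
Why: Imidazole-promoted silyl ether formation on a primary allylic alcohol, which creates no stereocentre and leaves the 2Z olefin of nerol untouched.

Step 2
Reactants: 2 neryl TBS ether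
Product: 4 (2E,6Z)-8-(TBSO)-2,6-dimethylocta-2,6-dienal, via allylic alcohol 3 (not isolated)
Conditions: SeO2 (10 mol%), t-BuOOH, salicylic acid (cat.), CH2Cl2, rt; then MnO2 on the crude mixture, CH2Cl2, rt
Reagents that add atoms: tert-butyl hydroperoxide, CC(C)(C)OO (source of the new oxygen, passed on by the SeO2 catalyst)
Why: Selenium dioxide allylic oxidation (ene reaction then [2,3]-shift) attacks the E-methyl group of the electron-rich distal olefin (the 2,3-olefin is deactivated by its allylic silyloxy group), which fixes the 6E geometry, and MnO2 converges alcohol and aldehyde on the enal.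

Step 3
Reactants: 4 (2E,6Z)-8-(TBSO)-2,6-dimethylocta-2,6-dienal
Product: 5 tert-butyl{[(2Z,6E)-3,7-dimethylnona-2,6,8-trien-1-yl]oxy}dimethylsilane
Conditions: Ph3PCH3Br, KOt-Bu, THF, 0 °C → rt
Reagents that add atoms: methyltriphenylphosphonium bromide, C[P+](c1ccccc1)(c1ccccc1)c1ccccc1.[Br-]
Why: Wittig methylenation of the enal with a non-stabilised ylide gives the terminal 1,3-diene without disturbing the E-trisubstituted olefin.

Step 4
Reactants: 6 prop-2-yn-1-ol (propargyl alcohol)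
Product: 7 (2Z)-2-(iodomethylidene)but-3-en-1-ol
Conditions: CH2=CHMgBr (2.5 equiv), CuI (10 mol%), THF, −10 °C → rt; then I2, −78 → 0 °C
Reagents that add atoms: vinylmagnesium bromide, C=C[Mg]Br; iodine, II
Why: Copper-catalysed anti-carbomagnesiation of propargyl alcohol (Duboudin reaction) places the vinyl group on C2 and magnesium on C3 in a five-membered alkoxide chelate, so iodinolysis with retention gives only the Z-iodoalkene (iodine cis to CH2OH), which later fixes the C10=C11 geometry.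

Step 5
Reactants: 5 tert-butyl{[(2Z,6E)-3,7-dimethylnona-2,6,8-trien-1-yl]oxy}dimethylsilane; 7 (2Z)-2-(iodomethylidene)but-3-en-1-ol
Product: 9 (2Z,6E,10Z)-12-(TBSO)-2-ethenyl-6,10-dimethyldodeca-2,6,10-trien-1-ol, via alkylborane 8 (not isolated)
Conditions: 9-BBN, THF, 0 °C → rt; then 7, Pd(dppf)Cl2 (5 mol%), AsPh3, aq. K3PO4, DMF, rt
Reagents that add atoms: none
Why: 9-BBN adds only to the terminal carbon of the monosubstituted end of the 1,3-diene (trisubstituted olefins are inert), and the B-alkyl Suzuki–Miyaura coupling with the alkenyl iodide proceeds with retention, so C9 ends up cis to the CH2OH carbon.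

Step 6
Reactants: 9 (2Z,6E,10Z)-12-(TBSO)-2-ethenyl-6,10-dimethyldodeca-2,6,10-trien-1-ol
Product: 10 {(2R,3S)-3-[(3E,7Z)-9-(TBSO)-3,7-dimethylnona-3,7-dien-1-yl]-2-ethenyloxiran-2-yl}methanol
Conditions: Ti(Oi-Pr)4 (20 mol%), D-(−)-diethyl tartrate (26 mol%), t-BuOOH, 4 Å MS, CH2Cl2, −25 °C
Reagents that add atoms: tert-butyl hydroperoxide, CC(C)(C)OO
Why: Sharpless asymmetric epoxidation of the only free allylic alcohol, in which D-(−)-tartrate delivers oxygen to the face that gives C10 S and C11 R (the mirror image of the face used by L-(+)-tartrate, which gives 2S-epoxy alcohols), while the homoallylic vinyl group and the other olefins do not react.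

Step 7
Reactants: 10 {(2R,3S)-3-[(3E,7Z)-9-(TBSO)-3,7-dimethylnona-3,7-dien-1-yl]-2-ethenyloxiran-2-yl}methanol
Product: 11 {(2R,3S)-3-(2-{(2S,3S)-3-[(3Z)-5-(TBSO)-3-methylpent-3-en-1-yl]-2-methyloxiran-2-yl}ethyl)-2-ethenyloxiran-2-yl}methanol
Conditions: L-fructose-derived Shi ketone (30 mol%), Oxone (2KHSO5·KHSO4·K2SO4), K2CO3, Bu4NHSO4, MeCN/dimethoxymethane/aq. Na2B4O7 buffer (pH 10.5), 0 °C
Reagents that add atoms: potassium peroxymonosulfate (Oxone), [K+].[O-]S(=O)(=O)OO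
Why: Shi asymmetric epoxidation, in which the chiral dioxirane attacks the only unfunctionalised electron-rich trisubstituted olefin (C2=C3 is deactivated by its allylic silyloxy group, the terminal vinyl group is a poor substrate) through the spiro transition state, the L-fructose ketone giving the (6S,7S)-epoxide (the D-fructose ketone gives R,R).

Step 8
Reactants: 11 {(2R,3S)-3-(2-{(2S,3S)-3-[(3Z)-5-(TBSO)-3-methylpent-3-en-1-yl]-2-methyloxiran-2-yl}ethyl)-2-ethenyloxiran-2-yl}methanol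
Product: 14 (1R,2S,5R,9S)-9-[(3Z)-5-(TBSO)-3-methylpent-3-en-1-yl]-1-ethenyl-2-hydroxy-5-methyl-6,8-dioxabicyclo[3.2.2]nonan-7-one, via bis-epoxy acid 12 (not isolated), via hydroxy epoxy-lactone 13 (not isolated)
Conditions: TEMPO (20 mol%), PhI(OAc)2 (2.4 equiv), MeCN/pH 7 phosphate buffer, 0 °C → rt; acidify to pH 4 and extract into CH2Cl2; then CSA (20 mol%), CH2Cl2 (0.01 M), −20 °C → rt
Reagents that add atoms: water, O
Why: Proposed new method: oxidation of the primary alcohol gives glycidic acid 12, whose carboxyl group (the electron-poor glycidate oxygen being a poor competitor) opens the protonated 6,7-epoxide at tertiary C7 with inversion to give ε-lactone 13, after which the freed C6 hydroxyl, held over C11 by the planar lactone, opens the vinyl epoxide at the allylic tertiary carbon (6-exo) rather than at C10 with inversion, so C7 (R) and C11 (R) are set by double inversion while C6 (S) and C10 (S) are carried over from the two epoxides; the closest known reaction types are acid-catalysed epoxy-acid lactonisation and acid-catalysed hydroxy vinyl-epoxide cyclisation at the allylic carbon.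

Step 9
Reactants: 6 prop-2-yn-1-ol
Product: 16 (2Z)-3-iodo-2-methylprop-2-en-1-yl acetate, via iodoalkenyl alkoxide 15 (not isolated)
Conditions: MeMgBr (2.5 equiv), CuI (10 mol%), THF, −10 °C → rt; I2, −78 → 0 °C; then Ac2O, DMAP (cat.), 0 °C → rt
Reagents that add atoms: methylmagnesium bromide, C[Mg]Br; iodine, II; acetic anhydride, CC(=O)OC(C)=O
Why: The same copper-catalysed anti-carbomagnesiation gives the chelated Z-alkenylmagnesium species, iodinolysis with retention gives the Z-iodide (iodine cis to the oxygenated carbon), and the magnesium alkoxide is acetylated in the same flask.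

Step 10
Reactants: 14 (1R,2S,5R,9S)-9-[(3Z)-5-(TBSO)-3-methylpent-3-en-1-yl]-1-ethenyl-2-hydroxy-5-methyl-6,8-dioxabicyclo[3.2.2]nonan-7-one; 16 (2Z)-3-iodo-2-methylprop-2-en-1-yl acetate
Product: 18 (2Z)-5-[(1R,2S,5R,9S)-9-[(3Z)-5-(TBSO)-3-methylpent-3-en-1-yl]-2-hydroxy-5-methyl-7-oxo-6,8-dioxabicyclo[3.2.2]nonan-1-yl]-2-methylpent-2-en-1-yl acetate, via alkylborane 17 (not isolated)
Conditions: 9-BBN (3 equiv), THF, rt; then 16, Pd(dppf)Cl2 (5 mol%), AsPh3, aq. K3PO4, DMF, rt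
Reagents that add atoms: none
Why: 9-BBN hydroborates the only monosubstituted olefin at its terminal carbon (the lactone and the trisubstituted olefin are inert at room temperature), and B-alkyl Suzuki–Miyaura coupling with the Z-alkenyl iodide retains the 14Z geometry because oxidative addition into the carbon–iodine bond is much faster than ionisation of the allylic acetate.

Step 11
Reactants: 18 (2Z)-5-[(1R,2S,5R,9S)-9-[(3Z)-5-(TBSO)-3-methylpent-3-en-1-yl]-2-hydroxy-5-methyl-7-oxo-6,8-dioxabicyclo[3.2.2]nonan-1-yl]-2-methylpent-2-en-1-yl acetate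
Product: 19 (2Z)-5-[(1R,2S,5R,9S)-2-hydroxy-9-[(3Z)-5-hydroxy-3-methylpent-3-en-1-yl]-5-methyl-7-oxo-6,8-dioxabicyclo[3.2.2]nonan-1-yl]-2-methylpent-2-en-1-yl acetate (CNP0174851.1)
Conditions: HF·pyridine, pyridine/THF, 0 °C → rt
Reagents that add atoms: none
Why: Fluoride-driven cleavage of the primary silyl ether (Si–F bond formation) leaves the acetate, the lactone and both olefins untouched and affects no stereocentre.

**Compound list**

1 | nerol, (2Z)-3,7-dimethylocta-2,6-dien-1-ol | CC(C)=CCC/C(C)=C\CO | starting material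
2 | tert-butyl{[(2Z)-3,7-dimethylocta-2,6-dien-1-yl]oxy}dimethylsilane | CC(C)=CCC/C(C)=C\CO[Si](C)(C)C(C)(C)C | intermediate
3 | (2E,6Z)-8-(TBSO)-2,6-dimethylocta-2,6-dien-1-ol | OC/C(C)=C/CC/C(C)=C\CO[Si](C)(C)C(C)(C)C | intermediate
4 | (2E,6Z)-8-(TBSO)-2,6-dimethylocta-2,6-dienal | O=C/C(C)=C/CC/C(C)=C\CO[Si](C)(C)C(C)(C)C | intermediate
5 | tert-butyl{[(2Z,6E)-3,7-dimethylnona-2,6,8-trien-1-yl]oxy}dimethylsilane | C=C/C(C)=C/CC/C(C)=C\CO[Si](C)(C)C(C)(C)C | intermediate
6 | prop-2-yn-1-ol | C#CCO | starting material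
7 | (2Z)-2-(iodomethylidene)but-3-en-1-ol | OC/C(C=C)=C\I | intermediate
8 | 9-[(3E,7Z)-9-(TBSO)-3,7-dimethylnona-3,7-dien-1-yl]-9-borabicyclo[3.3.1]nonane | C1CCC2CCCC1B2CC/C(C)=C/CC/C(C)=C\CO[Si](C)(C)C(C)(C)C | intermediate
9 | (2Z,6E,10Z)-12-(TBSO)-2-ethenyl-6,10-dimethyldodeca-2,6,10-trien-1-ol | C=C/C(CO)=C/CC/C(C)=C/CC/C(C)=C\CO[Si](C)(C)C(C)(C)C | intermediate
10 | {(2R,3S)-3-[(3E,7Z)-9-(TBSO)-3,7-dimethylnona-3,7-dien-1-yl]-2-ethenyloxiran-2-yl}methanol | C=C[C@]1(CO)O[C@H]1CC/C(C)=C/CC/C(C)=C\CO[Si](C)(C)C(C)(C)C | intermediate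
11 | {(2R,3S)-3-(2-{(2S,3S)-3-[(3Z)-5-(TBSO)-3-methylpent-3-en-1-yl]-2-methyloxiran-2-yl}ethyl)-2-ethenyloxiran-2-yl}methanol | C=C[C@]1(CO)O[C@H]1CC[C@]2(C)O[C@H]2CC/C(C)=C\CO[Si](C)(C)C(C)(C)C | intermediate
12 | (2S,3S)-3-(2-{(2S,3S)-3-[(3Z)-5-(TBSO)-3-methylpent-3-en-1-yl]-2-methyloxiran-2-yl}ethyl)-2-ethenyloxirane-2-carboxylic acid | C=C[C@]1(C(=O)O)O[C@H]1CC[C@]2(C)O[C@H]2CC/C(C)=C\CO[Si](C)(C)C(C)(C)C | intermediate
13 | (3S,4S,7R)-3,4-epoxy-3-ethenyl-7-[(1S,4Z)-6-(TBSO)-1-hydroxy-4-methylhex-4-en-1-yl]-7-methyloxepan-2-one | C=C[C@]12O[C@H]1CC[C@@](C)(OC2=O)[C@@H](O)CC/C(C)=C\CO[Si](C)(C)C(C)(C)C | intermediate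
14 | (1R,2S,5R,9S)-9-[(3Z)-5-(TBSO)-3-methylpent-3-en-1-yl]-1-ethenyl-2-hydroxy-5-methyl-6,8-dioxabicyclo[3.2.2]nonan-7-one | C=C[C@@]12O[C@@H](CC/C(C)=C\CO[Si](C)(C)C(C)(C)C)[C@@](C)(CC[C@@H]1O)OC2=O | intermediate
15 | bromomagnesium (2Z)-3-iodo-2-methylprop-2-en-1-olate | C/C(C[O-])=C/I.[Mg+2].[Br-] | intermediate
16 | (2Z)-3-iodo-2-methylprop-2-en-1-yl acetate | CC(=O)OC/C(C)=C\I | intermediate
17 | 9-BBN adduct of 14: 1-[2-(9-borabicyclo[3.3.1]nonan-9-yl)ethyl] with the C2 oxygen as its 9-BBN borinate | C1CCC2CCCC1B2CC[C@@]34O[C@@H](CC/C(C)=C\CO[Si](C)(C)C(C)(C)C)[C@@](C)(CC[C@@H]3OB5C6CCCC5CCC6)OC4=O | intermediate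
18 | (2Z)-5-[(1R,2S,5R,9S)-9-[(3Z)-5-(TBSO)-3-methylpent-3-en-1-yl]-2-hydroxy-5-methyl-7-oxo-6,8-dioxabicyclo[3.2.2]nonan-1-yl]-2-methylpent-2-en-1-yl acetate | CC(=O)OC/C(C)=C\CC[C@@]12O[C@@H](CC/C(C)=C\CO[Si](C)(C)C(C)(C)C)[C@@](C)(CC[C@@H]1O)OC2=O | intermediate
19 | (2Z)-5-[(1R,2S,5R,9S)-2-hydroxy-9-[(3Z)-5-hydroxy-3-methylpent-3-en-1-yl]-5-methyl-7-oxo-6,8-dioxabicyclo[3.2.2]nonan-1-yl]-2-methylpent-2-en-1-yl acetate | CC(=O)OC/C(C)=C\CC[C@@]12O[C@@H](CC/C(C)=C\CO)[C@@](C)(CC[C@@H]1O)OC2=O | target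

**Step count**

Total steps: 11. Longest linear sequence: 9 (steps 1, 2, 3, 5, 6, 7, 8, 10, 11 from nerol).

**Three steps most likely to fail, each with a fallback**

Step 8 (oxidation-triggered double epoxide opening). The risks are attack of the C6 hydroxyl at C10 instead of C11, and acid-induced loss of the vinyl glycidate (butenolide formation or decarboxylation) before lactonisation. The fallback sets out from 11, returns at 14, and reverses the order of ring formation so that no substitution next to a carbonyl is needed. Silylate 11 (Et3SiCl, imidazole) to the bis-epoxy triethylsilyl ether F1. Treat it with BF3·OEt2 in CH2Cl2 at −78 °C and quench with water: the 6,7-epoxide oxygen opens the activated vinyl epoxide at allylic C11 and the resulting epoxonium ion is hydrolysed at tertiary C7, which gives the oxepane diol F2 with the same four configurations. Remove the triethylsilyl group (PPTS, MeOH, 0 °C) to give the oxepane triol F3. Close the lactone by TEMPO/PhI(OAc)2 oxidative lactonisation of the primary alcohol onto the C7 hydroxyl, which gives 14.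

Step 10 (late hydroboration/B-alkyl Suzuki coupling). The risks are sluggish hydroboration beside the quaternary centre, and base or zerovalent palladium attacking the lactone or the allylic acetate. The fallback sets out from 14 (and 6), returns at 18, and replaces the boron/palladium coupling by a nickel-catalysed reductive coupling of two halides. Oxidise borane 17 with NaBO3 to the primary alcohol F4 and convert it into the primary iodide F5 (I2, PPh3, imidazole; the hindered secondary hydroxyl does not react). Prepare free (2Z)-3-iodo-2-methylprop-2-en-1-ol F6 from 6 by running step 9 with a water quench in place of acetic anhydride. Couple F5 with F6 (NiI2, 4,4′-di-tert-butyl-2,2′-bipyridine, Zn dust, dimethylacetamide, rt; alkene geometry retained) to the C16 alcohol F7. Acetylate its primary allylic hydroxyl selectively (Ac2O, pyridine, −20 °C) to reach 18.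

Step 6 (Sharpless epoxidation of the cross-conjugated dienol). The risks are lower rate and selectivity for this Z-type 2-substituted allylic alcohol, and opening of the vinyl epoxide by Ti(Oi-Pr)4. The fallback sets out from 9, returns at 18, and attaches the C13–C17 arm first so that an ordinary trisubstituted allylic alcohol is epoxidised. Hydroborate the vinyl group of 9 with 9-BBN to the bis-boron adduct F8 and couple it with 16 (Pd(dppf)Cl2, AsPh3, aq. K3PO4) to the tetraene alcohol F9. Sharpless epoxidation with D-(−)-diethyl tartrate gives the epoxy alcohol F10, and Shi epoxidation with the L-fructose ketone gives the bis-epoxy alcohol F11. TEMPO/PhI(OAc)2 oxidation gives the bis-epoxy acid F12, which lactonises under CSA to the hydroxy epoxy-lactone F13. Because the vinyl activation is now absent, the second ring is closed through the C6 alkoxide (NaN(SiMe3)2, THF, −78 → 0 °C; 6-exo attack at the lactone α-carbon), which gives 18 directly.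

**Further compounds**

F1 | step 8 | C18 triethylsilyl ether of 11 | C=C[C@]1(CO[Si](CC)(CC)CC)O[C@H]1CC[C@]2(C)O[C@H]2CC/C(C)=C\CO[Si](C)(C)C(C)(C)C
F2 | step 8 | (2S,3R,6S,7S)-7-ethenyl-2-[(3Z)-5-(TBSO)-3-methylpent-3-en-1-yl]-3-methyl-7-[(triethylsilyloxy)methyl]oxepane-3,6-diol | C=C[C@@]1(CO[Si](CC)(CC)CC)O[C@@H](CC/C(C)=C\CO[Si](C)(C)C(C)(C)C)[C@@](C)(CC[C@@H]1O)O
F3 | step 8 | (2S,3R,6S,7S)-7-ethenyl-7-(hydroxymethyl)-2-[(3Z)-5-(TBSO)-3-methylpent-3-en-1-yl]-3-methyloxepane-3,6-diol | C=C[C@@]1(CO)O[C@@H](CC/C(C)=C\CO[Si](C)(C)C(C)(C)C)[C@@](C)(CC[C@@H]1O)O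
F4 | step 10 | (1R,2S,5R,9S)-2-hydroxy-1-(2-hydroxyethyl)-9-[(3Z)-5-(TBSO)-3-methylpent-3-en-1-yl]-5-methyl-6,8-dioxabicyclo[3.2.2]nonan-7-one | OCC[C@@]12O[C@@H](CC/C(C)=C\CO[Si](C)(C)C(C)(C)C)[C@@](C)(CC[C@@H]1O)OC2=O
F5 | step 10 | (1R,2S,5R,9S)-2-hydroxy-1-(2-iodoethyl)-9-[(3Z)-5-(TBSO)-3-methylpent-3-en-1-yl]-5-methyl-6,8-dioxabicyclo[3.2.2]nonan-7-one | ICC[C@@]12O[C@@H](CC/C(C)=C\CO[Si](C)(C)C(C)(C)C)[C@@](C)(CC[C@@H]1O)OC2=O
F6 | step 10 | (2Z)-3-iodo-2-methylprop-2-en-1-ol | C/C(CO)=C/I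
F7 | step 10 | (1R,2S,5R,9S)-2-hydroxy-1-[(3Z)-5-hydroxy-4-methylpent-3-en-1-yl]-9-[(3Z)-5-(TBSO)-3-methylpent-3-en-1-yl]-5-methyl-6,8-dioxabicyclo[3.2.2]nonan-7-one | OC/C(C)=C\CC[C@@]12O[C@@H](CC/C(C)=C\CO[Si](C)(C)C(C)(C)C)[C@@](C)(CC[C@@H]1O)OC2=O
F8 | step 6 | 9-BBN adduct of 9 (boron on the terminal carbon of the former vinyl group, the CH2OH oxygen as its 9-BBN borinate) | C1CCC2CCCC1B2CC/C(COB3C4CCCC3CCC4)=C/CC/C(C)=C/CC/C(C)=C\CO[Si](C)(C)C(C)(C)C
F9 | step 6 | (2Z,6Z,10E,14Z)-16-(TBSO)-6-(hydroxymethyl)-2,10,14-trimethylhexadeca-2,6,10,14-tetraen-1-yl acetate | CC(=O)OC/C(C)=C\CC/C(CO)=C/CC/C(C)=C/CC/C(C)=C\CO[Si](C)(C)C(C)(C)C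
F10 | step 6 | (2Z)-5-{(2R,3S)-3-[(3E,7Z)-9-(TBSO)-3,7-dimethylnona-3,7-dien-1-yl]-2-(hydroxymethyl)oxiran-2-yl}-2-methylpent-2-en-1-yl acetate | CC(=O)OC/C(C)=C\CC[C@]1(CO)O[C@H]1CC/C(C)=C/CC/C(C)=C\CO[Si](C)(C)C(C)(C)C
F11 | step 6 | (2Z)-5-[(2R,3S)-2-(hydroxymethyl)-3-(2-{(2S,3S)-3-[(3Z)-5-(TBSO)-3-methylpent-3-en-1-yl]-2-methyloxiran-2-yl}ethyl)oxiran-2-yl]-2-methylpent-2-en-1-yl acetate | CC(=O)OC/C(C)=C\CC[C@]1(CO)O[C@H]1CC[C@]2(C)O[C@H]2CC/C(C)=C\CO[Si](C)(C)C(C)(C)C
F12 | step 6 | (2S,3S)-2-[(3Z)-5-acetoxy-4-methylpent-3-en-1-yl]-3-(2-{(2S,3S)-3-[(3Z)-5-(TBSO)-3-methylpent-3-en-1-yl]-2-methyloxiran-2-yl}ethyl)oxirane-2-carboxylic acid | CC(=O)OC/C(C)=C\CC[C@]1(C(=O)O)O[C@H]1CC[C@]2(C)O[C@H]2CC/C(C)=C\CO[Si](C)(C)C(C)(C)C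
F13 | step 6 | (2Z)-5-{(3S,4S,7R)-3,4-epoxy-7-[(1S,4Z)-6-(TBSO)-1-hydroxy-4-methylhex-4-en-1-yl]-7-methyl-2-oxooxepan-3-yl}-2-methylpent-2-en-1-yl acetate | CC(=O)OC/C(C)=C\CC[C@]12O[C@H]1CC[C@@](C)(OC2=O)[C@@H](O)CC/C(C)=C\CO[Si](C)(C)C(C)(C)C
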